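# Proposed total synthesis of CNP0303917.1 (33) via a silyl glyoxylate three-component coupling

Abbreviations: PMB = 4-methoxybenzyl, TBS = tert-butyldimethylsilyl, TES = triethylsilyl. Germacrane numbering is used for the ring atoms throughout.

## The problem

Target 33 is a melampolide-type germacranolide: a cyclodeca-1(10),4-diene with a Z olefin at C1=C10 and an E olefin at C4=C5, cis-fused across C6–C7 to an α-methylene-γ-butyrolactone. Four contiguous oxygen-bearing stereocentres run from C6 to C9 (6S,7S,8S,9R). C7 is a tertiary carbinol at the ring fusion, C8 carries a free secondary hydroxyl and O9 carries an angelate. A synthesis must close a strained ten-membered ring holding two trisubstituted olefins of opposite geometry, set the C6–C9 tetrad, and tell three neighbouring oxygens apart so that only O9 is acylated. Only C9 is easily taken from the chiral pool; its ether oxygen can steer C8 by chelation, the enolate geometry together with C8 can steer C7, and the fully substituted C7 is the only handle on C6. The fragile parts are the α-methylene lactone (Michael acceptor, and any lactone enolate at C11 would expel O7), the angelate (isomerises to the tiglate and migrates to O8 under base), the allylic C6–O and C9–O bonds, and the 1,5-diene (Cope and transannular reactions on heating or in acid). The feature that opens the structure is C7 itself: it is bonded to O7, C6, C8 and C11, so it is a glycolate carbon at the glyoxylate oxidation level. It can first accept C11 as an acetylide and then, after a silicon shift from carbon to oxygen, donate to C8 as an enolate.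

## Retrosynthesis

**Ester and silyl ethers (33 from 32, 32 from 29 and 30).** The O9–acyl bond is cut last but one, because an angelate would not survive hydride reduction, chromium chemistry or carbonylation. Angelic acid 30 is attached to the single free hydroxyl of 29, and the two silyl ethers of 32 are removed at the end under acidic fluoride conditions. This requires that O9 be distinguishable from O7 and O8 from the start: O9 carries a PMB ether, O7 and O8 carry silyl ethers.

**Lactone (28 from 27).** The C11–C12 and O6–C12 bonds are cut, which removes carbon monoxide and leaves the homopropargylic alcohol 27. The neighbouring option, α-methylenation of a saturated lactone, needs an enolate at C11 that would eliminate O7. The alkyne route never forms that enolate and gives the exocyclic methylene directly. The forward reaction must close onto O6 only, so O7, O8 and O9 stay protected.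

**Ten-membered ring (26 from 25).** The C5–C6 bond is cut to a vinyl iodide and an aldehyde (Nozaki–Hiyama–Kishi closure). Ring-closing metathesis at either trisubstituted olefin would leave the olefin geometry to the ring, and a C2–C3 alkylation would need extra activating groups. The C5–C6 cut places the aldehyde on the carbon that a glyoxylate ester supplies and keeps the preformed E-vinyl iodide geometry. The forward reaction must give the 6S alcohol and tolerate the silylalkyne.

**Adjustment of C6 and O8 (25 from 24, 23 and 22).** Aldehyde 25 comes from ester 22 by silylation of O8 (23), reduction (24) and oxidation. No skeletal bond changes.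

**Key disconnection (22 from 19, 17 and 14).** The C7–C11 and C7–C8 bonds are cut in one operation to the acetylide 19 (C11, C13), the silyl glyoxylate 17 (C7, C6) and the α-alkoxy aldehyde 14. Compared with adding an acetylide to a preformed α-keto ester, or with a separate glycolate aldol, this uses three simple pieces, installs the O7 silyl ether without a protection step, and sets C7 and C8 together. Aldehyde 14 is chosen to carry C8–C10 and C1–C5 with both olefins in place, so the coupling delivers every ring carbon except C12. The forward reaction must set C8 syn to C9 by chelation and C7 anti to C8 through a closed transition state.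

**Aldehyde (14 from 13, 12, 11 and 10; 10 from 5 and 8).** The C1=C10 olefin is cut by a Wittig disconnection to the α-alkoxy methyl ketone 8 and the ylide of phosphonium salt 5. α-Oxygenated methyl ketones give the Z trisubstituted olefin with non-stabilised ylides, which is the geometry needed. Doing this before the coupling avoids building a C10 ketone inside the crowded adduct. The diol of 11 is differentiated through the 4-methoxybenzylidene acetal 12, whose reductive opening leaves PMB on O9 (13).

**Small fragments.** Salt 5 comes from pent-4-yn-1-ol 1 through carboalumination–iodination (3, sets the E C4=C5 olefin and the C15 methyl) and the diiodide 4. Ketone 8 comes from the commercial glycerate acetonide 6 through Weinreb amide 7. Glyoxylate 17 comes from tert-butyl diazoacetate 15 through silyl diazoacetate 16. Acetylide 19 comes from ethynyltrimethylsilane 18.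

## Roads not taken

**Alternative 1:** Photo-thermal metathesis. The ring olefins C1=C10 and C4=C5 are traced back to a cyclobutane: [2+2] photocycloaddition of the lactone-fused 2-methylcyclohexenone A1 with 1-methylcyclobutene A2 would form C1–C10 and C4–C5 and give the tricyclic photoadduct A3, and thermal cycloreversion would then open the ten-membered diene.
- Merits: no high-dilution macrocyclisation, no stereocentre is created during ring formation, C6–C8 are fixed beforehand on a six-membered ring, and the O7/O8 acetonide leaves O9 distinct.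
- Weak points: A1 already needs three stereocentres and the lactone. The photoaddition must be head-to-tail and face-selective while creating a quaternary carbon. The ring opening needs temperatures at which a 1,5-diene also undergoes Cope rearrangement. The C9 ketone must then be reduced with control, and the methylene must be introduced through a lactone enolate that has O7 in the β-position.
- Comparison: this road is better at ring construction and at C6. The chosen plan sets against it convergence, olefin geometries fixed by dedicated reactions before the ring exists (steps 1 and 6), mild conditions, and a methylene lactone made without an enolate (step 19).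

**Alternative 2:** Pinacol closure across C8–C9. Reduction of the dialdehyde A4 with SmI2 (divalent samarium) or a divalent vanadium reagent would couple the C8 aldehyde with the C9 enal and give the ten-membered diol A5.
- Merits: ring closure and two stereocentres in one step, and C6/C7 are set earlier in an acyclic or five-membered setting.
- Weak points: the Z-enal is reduced first and its allylic ketyl can lose geometry or couple at the γ-position. The C8 aldehyde has an α-alkoxy group on C7 that a one-electron reductant can cleave. Two new centres must come out syn and in the right absolute sense in a medium ring. The resulting free C8/C9 diol must be mono-angeloylated at O9, and the methylene again has to go in through an enolate next to O7.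
- Comparison: at the ring-closing stage this road is more economical than the chosen plan, which closes the ring at C5–C6 and creates only C6 there. The chosen plan sets C7–C9 in an open chain from a chiral-pool C9 with O8 and O9 already differentiated (22), and it carries the alkyne for the lactone from the same step.

**Alternative 3:** Dichloroketene cycloaddition and Baeyer–Villiger oxidation. Dichloroketene A7 would add across the C6=C7 silyl enol ether A6 to form C6–C12 and C7–C11 in the dichlorocyclobutanone A8, and oxidative ring expansion would give the lactone.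
- Merits: a robust and scalable cycloaddition, favourable regiochemistry in both the cycloaddition and the oxygen insertion, and C6 and C7 are set together and stereospecifically from the enol ether geometry. The chosen plan cannot match this, since it leaves C6 to the ring closure of step 17.
- Weak points: facial control rests on the neighbouring acetonide only. A 3-siloxycyclobutanone is prone to ring opening. After dechlorination the methylene must be installed through an enolate β to O7. Nothing of the ten-membered ring exists yet, so both trisubstituted olefins and the macrocyclisation lie ahead.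
- Comparison: better for C6; the chosen plan is shorter to the full carbon skeleton, because 22 already contains every ring carbon, and it avoids the enolate.

Key step: step 13

## Assumptions

- The target SMILES is read as 6S,7S,8S,9R with 1(10)Z and 4E olefins and a (Z)-2-methylbut-2-enoate on O9.
- The aldehyde partner of the coupling (14) is taken in its elaborated form, with C1–C5 and both olefins already attached; this changes only spectator groups of the coupling.

## Route

Step 1
Reactants: 1 pent-4-yn-1-ol
Product: 3 (4E)-5-iodo-4-methylpent-4-en-1-ol, via alkenylalane 2 (not isolated)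
Conditions: Me3Al, Cp2ZrCl2 (cat.), CH2Cl2, 0 °C to rt; then I2, THF, −30 °C
Reagents that add atoms: trimethylaluminium, C[Al](C)C; iodine, [I][I]
Why: Negishi zirconium-catalysed carboalumination adds methyl and aluminium syn across the terminal alkyne with the metal at the terminus; iodinolysis with retention gives the E vinyl iodide that becomes C4=C5 with its C15 methyl.

Step 2
Reactants: 3 (4E)-5-iodo-4-methylpent-4-en-1-ol
Product: 4 (1E)-1,5-diiodo-2-methylpent-1-ene
Conditions: I2, PPh3, imidazole, CH2Cl2, 0 °C to rt
Reagents that add atoms: iodine, [I][I]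
Why: Appel-type iodination of the primary alcohol through the alkoxyphosphonium ion; the vinyl iodide is inert.

Step 3
Reactants: 4 (1E)-1,5-diiodo-2-methylpent-1-ene
Product: 5 [(4E)-5-iodo-4-methylpent-4-en-1-yl]triphenylphosphonium iodide
Conditions: PPh3, MeCN, reflux
Reagents that add atoms: triphenylphosphine, c1ccc(cc1)P(c1ccccc1)c1ccccc1
Why: SN2 quaternisation occurs only at the primary alkyl iodide; the sp2 C–I bond does not react with the phosphine.

Step 4
Reactants: 6 methyl (4S)-2,2-dimethyl-1,3-dioxolane-4-carboxylate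
Product: 7 (4S)-N-methoxy-N,2,2-trimethyl-1,3-dioxolane-4-carboxamide
Conditions: MeNHOMe·HCl, iPrMgCl, THF, −20 °C
Reagents that add atoms: N,O-dimethylhydroxylamine hydrochloride, CNOC.Cl
Why: Acyl substitution by the magnesium amide gives the Weinreb amide; the low temperature keeps the α-alkoxy stereocentre (future C9) intact.

Step 5
Reactants: 7 (4S)-N-methoxy-N,2,2-trimethyl-1,3-dioxolane-4-carboxamide
Product: 8 1-[(4S)-2,2-dimethyl-1,3-dioxolan-4-yl]ethan-1-one
Conditions: MeMgBr, THF, −78 to 0 °C
Reagents that add atoms: methylmagnesium bromide, C[Mg]Br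
Why: Grignard addition to the Weinreb amide stops at the chelated tetrahedral intermediate, which gives the methyl ketone (C10, C14) on work-up without over-addition.

Step 6
Reactants: 5 [(4E)-5-iodo-4-methylpent-4-en-1-yl]triphenylphosphonium iodide; 8 1-[(4S)-2,2-dimethyl-1,3-dioxolan-4-yl]ethan-1-one
Product: 10 (4R)-4-[(2Z,6E)-7-iodo-6-methylhepta-2,6-dien-2-yl]-2,2-dimethyl-1,3-dioxolane, via phosphorus ylide 9 (not isolated)
Conditions: NaN(SiMe3)2, THF, −78 °C; then 8, −78 °C to rt
Reagents that add atoms: none
Why: Wittig olefination with a salt-free non-stabilised ylide; α-oxygenated methyl ketones place the ylide chain cis to the oxygen-bearing carbon, which is the Z geometry needed at C1=C10. The vinyl iodide is inert to the ylide at low temperature, and the stereocentre is untouched (its descriptor changes from S to R only through CIP priorities).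

Step 7
Reactants: 10 (4R)-4-[(2Z,6E)-7-iodo-6-methylhepta-2,6-dien-2-yl]-2,2-dimethyl-1,3-dioxolane
Product: 11 (2R,3Z,7E)-8-iodo-3,7-dimethylocta-3,7-diene-1,2-diol
Conditions: AcOH/H2O (4:1), 40 °C
Reagents that add atoms: none
Why: Mild acid-catalysed acetal hydrolysis frees the C8/C9 diol without ionising the allylic C9–O bond.

Step 8
Reactants: 11 (2R,3Z,7E)-8-iodo-3,7-dimethylocta-3,7-diene-1,2-diol
Product: 12 (4R)-4-[(2Z,6E)-7-iodo-6-methylhepta-2,6-dien-2-yl]-2-(4-methoxyphenyl)-1,3-dioxolane (both acetal epimers)
Conditions: 4-MeOC6H4CH(OMe)2, PPTS (cat.), CH2Cl2, rt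
Reagents that add atoms: 4-methoxybenzaldehyde dimethyl acetal, COC(OC)c1ccc(OC)cc1
Why: Acid-catalysed transacetalisation gives the five-membered 4-methoxybenzylidene acetal; the configuration at the acetal carbon is irrelevant because that carbon becomes a CH2 in step 9.

Step 9
Reactants: 12 (4R)-4-[(2Z,6E)-7-iodo-6-methylhepta-2,6-dien-2-yl]-2-(4-methoxyphenyl)-1,3-dioxolane
Product: 13 (2R,3Z,7E)-8-iodo-2-[(4-methoxybenzyl)oxy]-3,7-dimethylocta-3,7-dien-1-ol
Conditions: iBu2AlH, CH2Cl2, −78 to 0 °C
Reagents that add atoms: none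
Why: Reductive acetal opening: aluminium binds the less hindered primary oxygen and hydride goes to the acetal carbon, so the PMB group stays on the secondary O9 and the C8 hydroxyl is freed.

Step 10
Reactants: 13 (2R,3Z,7E)-8-iodo-2-[(4-methoxybenzyl)oxy]-3,7-dimethylocta-3,7-dien-1-ol
Product: 14 (2R,3Z,7E)-8-iodo-2-[(4-methoxybenzyl)oxy]-3,7-dimethylocta-3,7-dienal
Conditions: Dess–Martin periodinane, NaHCO3, CH2Cl2, 0 °C
Reagents that add atoms: none
Why: Buffered Dess–Martin oxidation is non-basic, so the α-alkoxy β,γ-unsaturated aldehyde should form without epimerisation at C9 or olefin migration; it is used at once.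

Step 11
Reactants: 15 tert-butyl diazoacetate
Product: 16 tert-butyl 2-[tert-butyl(dimethyl)silyl]-2-diazoacetate
Conditions: TBSOTf, iPr2NEt, Et2O, −78 °C to rt
Reagents that add atoms: tert-butyldimethylsilyl trifluoromethanesulfonate, CC(C)(C)[Si](C)(C)OS(=O)(=O)C(F)(F)F
Why: Electrophilic C-silylation of the diazo carbon followed by deprotonation of the diazonium ion; a standard entry to silyl diazoacetates.

Step 12
Reactants: 16 tert-butyl 2-[tert-butyl(dimethyl)silyl]-2-diazoacetate
Product: 17 tert-butyl 2-[tert-butyl(dimethyl)silyl]-2-oxoacetate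
Conditions: KHSO5 (Oxone), NaHCO3, acetone/H2O/CH2Cl2, 0 °C
Reagents that add atoms: dimethyldioxirane (formed from KHSO5 and acetone), CC1(C)OO1
Why: Oxygen-atom transfer from the dioxirane to the diazo carbon with loss of N2 gives the acylsilane (silyl glyoxylate).

Step 13
Reactants: 18 ethynyltrimethylsilane; 17 tert-butyl 2-[tert-butyl(dimethyl)silyl]-2-oxoacetate; 14 (2R,3Z,7E)-8-iodo-2-[(4-methoxybenzyl)oxy]-3,7-dimethylocta-3,7-dienal
Product: 22 tert-butyl (2S,3S,4R,5Z,9E)-2-[(tert-butyldimethylsilyl)oxy]-3-hydroxy-10-iodo-4-[(4-methoxybenzyl)oxy]-5,9-dimethyl-2-[(trimethylsilyl)ethynyl]deca-5,9-dienoate, via trimethylsilylethynylmagnesium bromide 19 (not isolated), via magnesium alkoxide 20 (not isolated), via magnesium glycolate enolate 21 (not isolated)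
Conditions: 18, EtMgBr, Et2O, 0 °C to rt; toluene, −78 °C, then 17; then 14, −78 to −40 °C; aq. NH4Cl at −40 °C
Reagents that add atoms: none
Why: Acetylide 19 attacks the acylsilane carbonyl of 17 (C7–C11); the magnesium alkoxide 20 undergoes a [1,2]-Brook shift of silicon from carbon to oxygen, driven by the ester-stabilised carbanion; the (Z)-glycolate enolate 21 then adds to aldehyde 14 (C7–C8). The closest known reaction type is the three-component coupling of silyl glyoxylates with metal acetylides and aldehydes by a Brook rearrangement–glycolate aldol cascade. No ring is closed. C8 is controlled by C9: in weakly coordinating ether/toluene the bromomagnesium centre should bind the aldehyde oxygen and the PMB ether oxygen in a five-membered chelate, and the enolate enters anti to the C10 alkenyl group, giving the 8,9-syn arrangement (8S). C7 is controlled by the enolate geometry and the closed transition state: the silyloxy group is cis to O–Mg because the Brook shift occurs within the alkoxide–ester chelate, and because the chelated aldehyde chain must sit axial in the six-membered transition state, the silyloxy group ends anti to the new C8 hydroxyl (7S) with the alkyne syn. The step also needs chemoselectivity of 19 for the acylsilane (17 is added to 19 before 14 is introduced), α- rather than γ-attack of the propargyl/allenyl enolate (usual for aldehydes in this reaction class), and survival of the vinyl iodide and the O7 silyl ether (low temperature and a cold quench to prevent silyl migration to O8).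

Step 14
Reactants: 22 tert-butyl (2S,3S,4R,5Z,9E)-2-[(tert-butyldimethylsilyl)oxy]-3-hydroxy-10-iodo-4-[(4-methoxybenzyl)oxy]-5,9-dimethyl-2-[(trimethylsilyl)ethynyl]deca-5,9-dienoate
Product: 23 tert-butyl (2S,3S,4R,5Z,9E)-2,3-bis[(tert-butyldimethylsilyl)oxy]-10-iodo-4-[(4-methoxybenzyl)oxy]-5,9-dimethyl-2-[(trimethylsilyl)ethynyl]deca-5,9-dienoate
Conditions: TBSOTf, 2,6-lutidine, CH2Cl2, −78 to −20 °C
Reagents that add atoms: tert-butyldimethylsilyl trifluoromethanesulfonate, CC(C)(C)[Si](C)(C)OS(=O)(=O)C(F)(F)F
Why: Silyl triflate with a hindered pyridine base silylates the hindered C8 hydroxyl without base-induced retro-aldol; the low temperature spares the tert-butyl ester.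

Step 15
Reactants: 23 tert-butyl (2S,3S,4R,5Z,9E)-2,3-bis[(tert-butyldimethylsilyl)oxy]-10-iodo-4-[(4-methoxybenzyl)oxy]-5,9-dimethyl-2-[(trimethylsilyl)ethynyl]deca-5,9-dienoate
Product: 24 (2R,3S,4R,5Z,9E)-2,3-bis[(tert-butyldimethylsilyl)oxy]-10-iodo-4-[(4-methoxybenzyl)oxy]-5,9-dimethyl-2-[(trimethylsilyl)ethynyl]deca-5,9-dien-1-ol
Conditions: iBu2AlH, CH2Cl2, −78 to 0 °C
Reagents that add atoms: none
Why: Hydride reduction of the ester to the primary C6 alcohol; the vinyl iodide, silylalkyne and ethers are inert to the aluminium hydride at this temperature (the C7 descriptor changes only through CIP priorities).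

Step 16
Reactants: 24 (2R,3S,4R,5Z,9E)-2,3-bis[(tert-butyldimethylsilyl)oxy]-10-iodo-4-[(4-methoxybenzyl)oxy]-5,9-dimethyl-2-[(trimethylsilyl)ethynyl]deca-5,9-dien-1-ol
Product: 25 (2S,3S,4R,5Z,9E)-2,3-bis[(tert-butyldimethylsilyl)oxy]-10-iodo-4-[(4-methoxybenzyl)oxy]-5,9-dimethyl-2-[(trimethylsilyl)ethynyl]deca-5,9-dienal
Conditions: Dess–Martin periodinane, NaHCO3, CH2Cl2, rt
Reagents that add atoms: none
Why: Dess–Martin oxidation of the neopentyl-type alcohol; the aldehyde has no α-hydrogen, so it cannot epimerise or eliminate.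

Step 17
Reactants: 25 (2S,3S,4R,5Z,9E)-2,3-bis[(tert-butyldimethylsilyl)oxy]-10-iodo-4-[(4-methoxybenzyl)oxy]-5,9-dimethyl-2-[(trimethylsilyl)ethynyl]deca-5,9-dienal
Product: 26 (1S,2E,6Z,8R,9S,10R)-9,10-bis[(tert-butyldimethylsilyl)oxy]-8-[(4-methoxybenzyl)oxy]-3,7-dimethyl-10-[(trimethylsilyl)ethynyl]cyclodeca-2,6-dien-1-ol
Conditions: CrCl2 (excess), NiCl2 (cat.), DMSO/THF, rt, high dilution (about 0.002 M)
Reagents that add atoms: none
Why: Intramolecular Nozaki–Hiyama–Kishi reaction: zerovalent nickel inserts into the C5–I bond, transmetalation gives an alkenyl–trivalent chromium species, and this adds to the C6 aldehyde with retention of the E olefin, closing the ten-membered ring. The 6S carbinol is expected from the conformer in which the C7 silyloxy group is anti to the forming bond and the slim alkynyl group lies beside the carbonyl oxygen; this point is flagged below.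

Step 18
Reactants: 26 (1S,2E,6Z,8R,9S,10R)-9,10-bis[(tert-butyldimethylsilyl)oxy]-8-[(4-methoxybenzyl)oxy]-3,7-dimethyl-10-[(trimethylsilyl)ethynyl]cyclodeca-2,6-dien-1-ol
Product: 27 (1S,2E,6Z,8R,9S,10R)-9,10-bis[(tert-butyldimethylsilyl)oxy]-10-ethynyl-8-[(4-methoxybenzyl)oxy]-3,7-dimethylcyclodeca-2,6-dien-1-ol
Conditions: K2CO3, MeOH, rt
Reagents that add atoms: none
Why: Methoxide-induced protiodesilylation removes only the alkynyl silicon; the alkyl TBS ethers are stable to carbonate in methanol.

Step 19
Reactants: 27 (1S,2E,6Z,8R,9S,10R)-9,10-bis[(tert-butyldimethylsilyl)oxy]-10-ethynyl-8-[(4-methoxybenzyl)oxy]-3,7-dimethylcyclodeca-2,6-dien-1-ol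
Product: 28 (3aR,4S,5R,6Z,10E,11aS)-3a,4-bis[(tert-butyldimethylsilyl)oxy]-5-[(4-methoxybenzyl)oxy]-6,10-dimethyl-3-methylidene-3a,4,5,8,9,11a-hexahydrocyclodeca[b]furan-2(3H)-one
Conditions: PdCl2 (cat.), PPh3, SnCl2, CO (several atm), MeCN, 65 °C
Reagents that add atoms: carbon monoxide, [C-]#[O+]
Why: Palladium-catalysed cyclocarbonylation of a homopropargylic alcohol: the C6 hydroxyl and CO give an alkoxycarbonyl–palladium species that adds syn across the alkyne in a 5-exo sense, and protonolysis of the vinyl–palladium bond leaves the exocyclic methylene. Only O6 is free, so the cis-fused 6,12-lactone forms, and no lactone enolate next to O7 is involved.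

Step 20
Reactants: 28 (3aR,4S,5R,6Z,10E,11aS)-3a,4-bis[(tert-butyldimethylsilyl)oxy]-5-[(4-methoxybenzyl)oxy]-6,10-dimethyl-3-methylidene-3a,4,5,8,9,11a-hexahydrocyclodeca[b]furan-2(3H)-one
Product: 29 (3aR,4S,5R,6Z,10E,11aS)-3a,4-bis[(tert-butyldimethylsilyl)oxy]-5-hydroxy-6,10-dimethyl-3-methylidene-3a,4,5,8,9,11a-hexahydrocyclodeca[b]furan-2(3H)-one
Conditions: DDQ, CH2Cl2/pH 7 buffer, 0 °C
Reagents that add atoms: none
Why: Oxidative PMB cleavage (benzylic oxidation to the oxocarbenium ion, then hydrolysis) frees O9 alone; buffering protects the silyl ethers and the acid-sensitive diene.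

Step 21
Reactants: 29 (3aR,4S,5R,6Z,10E,11aS)-3a,4-bis[(tert-butyldimethylsilyl)oxy]-5-hydroxy-6,10-dimethyl-3-methylidene-3a,4,5,8,9,11a-hexahydrocyclodeca[b]furan-2(3H)-one; 30 (2Z)-2-methylbut-2-enoic acid (angelic acid)
Product: 32 (3aR,4S,5R,6Z,10E,11aS)-3a,4-bis[(tert-butyldimethylsilyl)oxy]-6,10-dimethyl-3-methylidene-2-oxo-2,3,3a,4,5,8,9,11a-octahydrocyclodeca[b]furan-5-yl (2Z)-2-methylbut-2-enoate, via mixed anhydride 31 (not isolated)
Conditions: 30, 2,4,6-trichlorobenzoyl chloride, Et3N, toluene, rt; then 29, 80 °C
Reagents that add atoms: none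
Why: Yamaguchi-type esterification through the preformed mixed anhydride, run without a nucleophilic amine catalyst so that the angelate is not isomerised to the tiglate; O9 is the only free hydroxyl.

Step 22
Reactants: 32 (3aR,4S,5R,6Z,10E,11aS)-3a,4-bis[(tert-butyldimethylsilyl)oxy]-6,10-dimethyl-3-methylidene-2-oxo-2,3,3a,4,5,8,9,11a-octahydrocyclodeca[b]furan-5-yl (2Z)-2-methylbut-2-enoate
Product: 33 (3aS,4S,5R,6Z,10E,11aS)-3a,4-dihydroxy-6,10-dimethyl-3-methylidene-2-oxo-2,3,3a,4,5,8,9,11a-octahydrocyclodeca[b]furan-5-yl (2Z)-2-methylbut-2-enoate (target)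
Conditions: HF·pyridine, pyridine, THF, 0 °C to rt
Reagents that add atoms: none
Why: Fluoride-mediated desilylation under buffered acidic conditions removes both TBS ethers; the acidic medium suppresses O9-to-O8 acyl migration and conjugate addition to the methylene lactone.

## Compound list

1 | pent-4-yn-1-ol | C#CCCCO | starting material
2 | [(1E)-5-(dimethylalumanyloxy)-2-methylpent-1-en-1-yl]dimethylalumane | C[Al](C)OCCC/C(C)=C/[Al](C)C | intermediate
3 | (4E)-5-iodo-4-methylpent-4-en-1-ol | OCCC/C(C)=C/I | intermediate
4 | (1E)-1,5-diiodo-2-methylpent-1-ene | ICCC/C(C)=C/I | intermediate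
5 | [(4E)-5-iodo-4-methylpent-4-en-1-yl]triphenylphosphonium iodide | [I-].I/C=C(\C)CCC[P+](c1ccccc1)(c1ccccc1)c1ccccc1 | intermediate
6 | methyl (4S)-2,2-dimethyl-1,3-dioxolane-4-carboxylate | COC(=O)[C@@H]1COC(C)(C)O1 | starting material
7 | (4S)-N-methoxy-N,2,2-trimethyl-1,3-dioxolane-4-carboxamide | CON(C)C(=O)[C@@H]1COC(C)(C)O1 | intermediate
8 | 1-[(4S)-2,2-dimethyl-1,3-dioxolan-4-yl]ethan-1-one | CC(=O)[C@@H]1COC(C)(C)O1 | intermediate
9 | [(4E)-5-iodo-4-methylpent-4-en-1-ylidene]triphenyl-λ5-phosphane | I/C=C(\C)CCC=P(c1ccccc1)(c1ccccc1)c1ccccc1 | intermediate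
10 | (4R)-4-[(2Z,6E)-7-iodo-6-methylhepta-2,6-dien-2-yl]-2,2-dimethyl-1,3-dioxolane | C/C(=C/CC/C(C)=C/I)[C@@H]1COC(C)(C)O1 | intermediate
11 | (2R,3Z,7E)-8-iodo-3,7-dimethylocta-3,7-diene-1,2-diol | C/C(=C/CC/C(C)=C/I)[C@@H](O)CO | intermediate
12 | (4R)-4-[(2Z,6E)-7-iodo-6-methylhepta-2,6-dien-2-yl]-2-(4-methoxyphenyl)-1,3-dioxolane (acetal epimers) | C/C(=C/CC/C(C)=C/I)[C@@H]1COC(c2ccc(OC)cc2)O1 | intermediate
13 | (2R,3Z,7E)-8-iodo-2-[(4-methoxybenzyl)oxy]-3,7-dimethylocta-3,7-dien-1-ol | C/C(=C/CC/C(C)=C/I)[C@@H](OCc1ccc(OC)cc1)CO | intermediate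
14 | (2R,3Z,7E)-8-iodo-2-[(4-methoxybenzyl)oxy]-3,7-dimethylocta-3,7-dienal | C/C(=C/CC/C(C)=C/I)[C@@H](OCc1ccc(OC)cc1)C=O | intermediate
15 | tert-butyl diazoacetate | CC(C)(C)OC(=O)C=[N+]=[N-] | starting material
16 | tert-butyl 2-[tert-butyl(dimethyl)silyl]-2-diazoacetate | CC(C)(C)OC(=O)C(=[N+]=[N-])[Si](C)(C)C(C)(C)C | intermediate
17 | tert-butyl 2-[tert-butyl(dimethyl)silyl]-2-oxoacetate | CC(C)(C)OC(=O)C(=O)[Si](C)(C)C(C)(C)C | intermediate
18 | ethynyltrimethylsilane | C#C[Si](C)(C)C | starting material
19 | trimethylsilylethynylmagnesium bromide | C[Si](C)(C)C#C[Mg]Br | intermediate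
20 | bromomagnesium alkoxide of tert-butyl 2-[tert-butyl(dimethyl)silyl]-2-hydroxy-4-(trimethylsilyl)but-3-ynoate | C[Si](C)(C)C#CC(O[Mg]Br)(C(=O)OC(C)(C)C)[Si](C)(C)C(C)(C)C | intermediate
21 | bromomagnesium (Z)-enolate of tert-butyl 2-[(tert-butyldimethylsilyl)oxy]-4-(trimethylsilyl)but-3-ynoate | C[Si](C)(C)C#C/C(O[Si](C)(C)C(C)(C)C)=C(/O[Mg]Br)OC(C)(C)C | intermediate
22 | tert-butyl (2S,3S,4R,5Z,9E)-2-[(tert-butyldimethylsilyl)oxy]-3-hydroxy-10-iodo-4-[(4-methoxybenzyl)oxy]-5,9-dimethyl-2-[(trimethylsilyl)ethynyl]deca-5,9-dienoate | C[Si](C)(C)C#C[C@@](O[Si](C)(C)C(C)(C)C)(C(=O)OC(C)(C)C)[C@@H](O)[C@H](OCc1ccc(OC)cc1)/C(C)=C\CC/C(C)=C/I | intermediate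
23 | tert-butyl (2S,3S,4R,5Z,9E)-2,3-bis[(tert-butyldimethylsilyl)oxy]-10-iodo-4-[(4-methoxybenzyl)oxy]-5,9-dimethyl-2-[(trimethylsilyl)ethynyl]deca-5,9-dienoate | C[Si](C)(C)C#C[C@@](O[Si](C)(C)C(C)(C)C)(C(=O)OC(C)(C)C)[C@@H](O[Si](C)(C)C(C)(C)C)[C@H](OCc1ccc(OC)cc1)/C(C)=C\CC/C(C)=C/I | intermediate
24 | (2R,3S,4R,5Z,9E)-2,3-bis[(tert-butyldimethylsilyl)oxy]-10-iodo-4-[(4-methoxybenzyl)oxy]-5,9-dimethyl-2-[(trimethylsilyl)ethynyl]deca-5,9-dien-1-ol | C[Si](C)(C)C#C[C@@](O[Si](C)(C)C(C)(C)C)(CO)[C@@H](O[Si](C)(C)C(C)(C)C)[C@H](OCc1ccc(OC)cc1)/C(C)=C\CC/C(C)=C/I | intermediate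
25 | (2S,3S,4R,5Z,9E)-2,3-bis[(tert-butyldimethylsilyl)oxy]-10-iodo-4-[(4-methoxybenzyl)oxy]-5,9-dimethyl-2-[(trimethylsilyl)ethynyl]deca-5,9-dienal | C[Si](C)(C)C#C[C@@](O[Si](C)(C)C(C)(C)C)(C=O)[C@@H](O[Si](C)(C)C(C)(C)C)[C@H](OCc1ccc(OC)cc1)/C(C)=C\CC/C(C)=C/I | intermediate
26 | (1S,2E,6Z,8R,9S,10R)-9,10-bis[(tert-butyldimethylsilyl)oxy]-8-[(4-methoxybenzyl)oxy]-3,7-dimethyl-10-[(trimethylsilyl)ethynyl]cyclodeca-2,6-dien-1-ol | O[C@H]1/C=C(\C)CC/C=C(/C)[C@@H](OCc2ccc(OC)cc2)[C@H](O[Si](C)(C)C(C)(C)C)[C@@]1(O[Si](C)(C)C(C)(C)C)C#C[Si](C)(C)C | intermediate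
27 | (1S,2E,6Z,8R,9S,10R)-9,10-bis[(tert-butyldimethylsilyl)oxy]-10-ethynyl-8-[(4-methoxybenzyl)oxy]-3,7-dimethylcyclodeca-2,6-dien-1-ol | O[C@H]1/C=C(\C)CC/C=C(/C)[C@@H](OCc2ccc(OC)cc2)[C@H](O[Si](C)(C)C(C)(C)C)[C@@]1(O[Si](C)(C)C(C)(C)C)C#C | intermediate
28 | (3aR,4S,5R,6Z,10E,11aS)-3a,4-bis[(tert-butyldimethylsilyl)oxy]-5-[(4-methoxybenzyl)oxy]-6,10-dimethyl-3-methylidene-3a,4,5,8,9,11a-hexahydrocyclodeca[b]furan-2(3H)-one | C=C1C(=O)O[C@H]2/C=C(\C)CC/C=C(/C)[C@@H](OCc3ccc(OC)cc3)[C@H](O[Si](C)(C)C(C)(C)C)[C@@]12O[Si](C)(C)C(C)(C)C | intermediate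
29 | (3aR,4S,5R,6Z,10E,11aS)-3a,4-bis[(tert-butyldimethylsilyl)oxy]-5-hydroxy-6,10-dimethyl-3-methylidene-3a,4,5,8,9,11a-hexahydrocyclodeca[b]furan-2(3H)-one | C=C1C(=O)O[C@H]2/C=C(\C)CC/C=C(/C)[C@@H](O)[C@H](O[Si](C)(C)C(C)(C)C)[C@@]12O[Si](C)(C)C(C)(C)C | intermediate
30 | (2Z)-2-methylbut-2-enoic acid (angelic acid) | C/C=C(/C)C(=O)O | starting material
31 | (2Z)-2-methylbut-2-enoic 2,4,6-trichlorobenzoic anhydride | C/C=C(/C)C(=O)OC(=O)c1c(Cl)cc(Cl)cc1Cl | intermediate
32 | (3aR,4S,5R,6Z,10E,11aS)-3a,4-bis[(tert-butyldimethylsilyl)oxy]-6,10-dimethyl-3-methylidene-2-oxo-2,3,3a,4,5,8,9,11a-octahydrocyclodeca[b]furan-5-yl (2Z)-2-methylbut-2-enoate | C=C1C(=O)O[C@H]2/C=C(\C)CC/C=C(/C)[C@@H](OC(=O)/C(C)=C\C)[C@H](O[Si](C)(C)C(C)(C)C)[C@@]12O[Si](C)(C)C(C)(C)C | intermediate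
33 | (3aS,4S,5R,6Z,10E,11aS)-3a,4-dihydroxy-6,10-dimethyl-3-methylidene-2-oxo-2,3,3a,4,5,8,9,11a-octahydrocyclodeca[b]furan-5-yl (2Z)-2-methylbut-2-enoate | C=C1C(=O)O[C@H]2/C=C(\C)CC/C=C(/C)[C@@H](OC(=O)/C(C)=C\C)[C@H](O)[C@@]12O | target

## Step count and least certain steps

Total: 22 steps. Longest linear sequence: 18 steps (steps 1–3, 6–10, 13–22, from pent-4-yn-1-ol 1).

**Step 13 (key step).** The most likely failure is loss of chelation control. If the aldehyde reacts through a non-chelated chair, the enolate attacks the other face of C8 and the C7/C8 relationship changes with it. Further risks are attack through the γ-carbon of the propargyl/allenyl enolate, silyl migration from O7 to O8 followed by retro-aldol, and epimerisation of C9 in the β,γ-unsaturated aldehyde before it is consumed. The fallback sets out from 19 and 17 and comes back at 22, forming the two bonds in separate flasks. The Brook enolate 21 is quenched with acetic acid at −78 °C to give the racemic α-silyloxy ester F1. This is converted with LiN(iPr)2 and Me3SiCl into the silyl ketene acetal F2. F2 is added to aldehyde 14 that has been precomplexed with MgBr2·OEt2 in CH2Cl2 at −78 °C (chelation-controlled Mukaiyama aldol through an open transition state), and acidic work-up gives 22. This variant is expected to secure the C8/C9 syn relationship; the C7/C8 relationship would then rest on the open transition state and would have to be established.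

**Step 17 (Nozaki–Hiyama–Kishi closure).** The most likely failure is poor or reversed facial selectivity at C6, since the only control element is the quaternary C7 inside a flexible forming ring. Oligomerisation can compete if dilution is insufficient. The fallback sets out from 25 and comes back at 26, replacing substrate control in the C–C bond formation by reagent control in a reduction. If the closure gives the 6-epimeric alcohol F3, alone or mixed with 26, the material is oxidised with Dess–Martin periodinane to the macrocyclic enone F4. F4 is reduced with BH3·SMe2 and the (R)-configured B-methyl oxazaborolidine (Corey–Bakshi–Shibata reduction), the enantiomer predicted to give the 6S alcohol if C7 acts as the large group, which returns 26.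

**Step 19 (cyclocarbonylation).** The most likely failure is slow formation of the alkoxycarbonyl–palladium species at the hindered C6 hydroxyl. Then alkyne oligomerisation, loss of the O8 silyl group to the tin Lewis acid (followed by closure onto O8), or ionisation of the allylic lactone by zerovalent palladium can take over. The fallback sets out from 27 and comes back at 28 and uses radical chemistry. Alcohol 27 is acylated with PhSeC(O)Cl and pyridine to the Se-phenyl selenocarbonate F5. Bu3SnH and AIBN in hot benzene at high dilution generate the alkoxycarbonyl radical, which closes 5-exo onto the alkyne, and hydrogen transfer to the vinyl radical gives 28. The known weakness is loss of CO2 from an allylic alkoxycarbonyl radical, which the fast 5-exo closure has to outrun.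

**Step 21 (angeloylation).** The most likely failure is isomerisation of the angelate to the tiglate during a slow acylation of the hindered allylic O9, or silyl migration from O8 to O9 under the basic conditions. The fallback sets out from 29 and comes back at 32, building the Z olefin on the ester. Alcohol 29 is acylated with 2-[bis(2,2,2-trifluoroethoxy)phosphoryl]propanoic acid (carbodiimide, DMAP) to the phosphonopropionate F6. Still–Gennari olefination with KN(SiMe3)2, 18-crown-6 and acetaldehyde at −78 °C then gives the Z-2-methylbut-2-enoate 32.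

**Step 22 (final desilylation).** The most likely failure is incomplete cleavage of the tertiary silyl ether on O7 under conditions mild enough for the product. Forcing them invites acyl migration from O9 to O8, relactonisation onto O8, or acid-induced transannular cyclisation of the diene. The fallback sets out from 28 and comes back at 33, moving the difficult desilylation to a stage without the angelate.
- Lactone 28 is fully desilylated with HF·pyridine (longer time, gentle warming) to the diol F7.
- The secondary O8 alone is silylated with Et3SiCl and imidazole to give F8.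
- The PMB group is removed with DDQ to give F9.
- Yamaguchi angeloylation with 30 gives F10; the tertiary O7 hydroxyl is too hindered to be acylated.
- Brief treatment with HF·pyridine removes the triethylsilyl group and gives 33.

## Further compounds

F1 | step 13 | tert-butyl 2-[(tert-butyldimethylsilyl)oxy]-4-(trimethylsilyl)but-3-ynoate (racemic) | C[Si](C)(C)C#CC(O[Si](C)(C)C(C)(C)C)C(=O)OC(C)(C)C
F2 | step 13 | trimethylsilyl ketene acetal of F1 (1-tert-butoxy-2-[(tert-butyldimethylsilyl)oxy]-4-(trimethylsilyl)-1-[(trimethylsilyl)oxy]but-1-en-3-yne) | C[Si](C)(C)C#CC(O[Si](C)(C)C(C)(C)C)=C(O[Si](C)(C)C)OC(C)(C)C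
F3 | step 17 | C6 epimer of 26 (1R carbinol) | O[C@@H]1/C=C(\C)CC/C=C(/C)[C@@H](OCc2ccc(OC)cc2)[C@H](O[Si](C)(C)C(C)(C)C)[C@@]1(O[Si](C)(C)C(C)(C)C)C#C[Si](C)(C)C
F4 | step 17 | macrocyclic enone (C6 ketone of 26) | O=C1/C=C(\C)CC/C=C(/C)[C@@H](OCc2ccc(OC)cc2)[C@H](O[Si](C)(C)C(C)(C)C)[C@@]1(O[Si](C)(C)C(C)(C)C)C#C[Si](C)(C)C
F5 | step 19 | O6 Se-phenyl selenocarbonate of 27 | O=C([Se]c1ccccc1)O[C@H]1/C=C(\C)CC/C=C(/C)[C@@H](OCc2ccc(OC)cc2)[C@H](O[Si](C)(C)C(C)(C)C)[C@@]1(O[Si](C)(C)C(C)(C)C)C#C
F6 | step 21 | O9 2-[bis(2,2,2-trifluoroethoxy)phosphoryl]propanoate of 29 (epimers at the phosphonate carbon) | C=C1C(=O)O[C@H]2/C=C(\C)CC/C=C(/C)[C@@H](OC(=O)C(C)P(=O)(OCC(F)(F)F)OCC(F)(F)F)[C@H](O[Si](C)(C)C(C)(C)C)[C@@]12O[Si](C)(C)C(C)(C)C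
F7 | step 22 | O7,O8-diol of 28 (O9 PMB ether) | C=C1C(=O)O[C@H]2/C=C(\C)CC/C=C(/C)[C@@H](OCc3ccc(OC)cc3)[C@H](O)[C@@]12O
F8 | step 22 | O8 triethylsilyl ether of F7 | C=C1C(=O)O[C@H]2/C=C(\C)CC/C=C(/C)[C@@H](OCc3ccc(OC)cc3)[C@H](O[Si](CC)(CC)CC)[C@@]12O
F9 | step 22 | O9 alcohol from F8 | C=C1C(=O)O[C@H]2/C=C(\C)CC/C=C(/C)[C@@H](O)[C@H](O[Si](CC)(CC)CC)[C@@]12O
F10 | step 22 | O9 angelate of F9 (O8 triethylsilyl ether of 33) | C=C1C(=O)O[C@H]2/C=C(\C)CC/C=C(/C)[C@@H](OC(=O)/C(C)=C\C)[C@H](O[Si](CC)(CC)CC)[C@@]12O
A1 | alternative 1 | lactone-fused 2-methylcyclohexenone with O7/O8 acetonide | O=C1C(C)=C[C@@H]2OC(=O)C[C@]2(OC(C)(C)O3)[C@H]13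
A2 | alternative 1 | 1-methylcyclobutene | CC1=CCC1
A3 | alternative 1 | cis-anti-cis tricyclo[4.4.0.0(2,5)]decan-9-one photoadduct | O=C1[C@@]2(C)[C@@H]3CC[C@]3(C)[C@H]2[C@@H]4OC(=O)C[C@]4(OC(C)(C)O5)[C@H]15
A4 | alternative 2 | lactone dialdehyde (C8 aldehyde and C9 Z-enal, O7 methoxymethyl ether) | O=C[C@@]1(OCOC)CC(=O)O[C@H]1/C=C(\C)CC/C=C(/C)C=O
A5 | alternative 2 | ten-membered lactone-fused C8,C9-diol | C1C(=O)O[C@H]2/C=C(\C)CC/C=C(/C)[C@@H](O)[C@H](O)[C@@]12OCOC
A6 | alternative 3 | C6=C7 silyl enol ether | CC(C)(C)[Si](C)(C)OC(=CC1OCCO1)[C@H]2OC(C)(C)O[C@@H]2CO[Si](c3ccccc3)(c3ccccc3)C(C)(C)C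
A7 | alternative 3 | dichloroketene | ClC(Cl)=C=O
A8 | alternative 3 | 2,2-dichloro-3-siloxycyclobutanone | O=C1[C@@H](C2OCCO2)[C@@](O[Si](C)(C)C(C)(C)C)([C@H]3OC(C)(C)O[C@@H]3CO[Si](c4ccccc4)(c4ccccc4)C(C)(C)C)C1(Cl)Cl
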